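**Retrosynthetic overview**

1. Target 19 is traced back to the carvone-type enone 11 through redox changes at C2, hydroxyl-directed epoxidation of C1=C6, two separate senecioylations (ring hydroxyl first, side-chain hydroxyl after desilylation) and an α′-hydroxylation at C3 (ring locants as in 7-oxabicyclo[4.1.0]heptan-2-one: C1 = CMe, C2 = C=O, C3 = CH–O, C4 = CH–side chain, C5 = CH2, C6 = oxirane CH).
2. Key disconnection: the carbocycle of 11 is cut at C3–C4 and C1–C6 at once, giving dienal 7 (C4–C5–C6 plus the whole side chain) and tert-butyl 3-oxopentanoate 8 (C1–C2–C3 plus the ring methyl); forward, this is an amine-catalysed Michael addition followed by an acid-induced decarboxylative aldol condensation in one pot.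
3. Feature that allows it: ketone C2 has both α-carbons (C1, C3) in the six-membered ring and oxirane carbon C6 lies 1,5 to C2, so C1–C2–C3 is a butan-2-one 1,3-bis-nucleophile, C4–C5–C6 is an enal (C4 = β-carbon, C6 = former aldehyde carbon) and the oxirane is a masked C1=C6 enone double bond; the ester on C3 is a temporary activating group that leaves as CO2.
4. Dienal 7 comes from sulcatone 1, whose eight carbons are the complete side chain: proline-catalysed α-aminoxylation sets the carbinol centre, and the methyl ketone becomes the 1,1-disubstituted alkene by enol triflate formation and Heck coupling with acrolein.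
5. Order of ring formation: carbocycle in step 5, oxirane in step 11.

Key step: step 5

Remark: primed locants refer to the hepta-1,5-dien-2-yl side chain; in step 1 the copper-catalysed N–O cleavage is assumed to release the PhN fragment as azobenzene.

**Route**

Step 1
Reactants: 1 6-methylhept-5-en-2-one (sulcatone)
Product: 3 (3R)-3-hydroxy-6-methylhept-5-en-2-one, via anilinooxy ketone 2 (not isolated)
Conditions: L-proline (30 mol%), PhNO (slow addition), 1 in excess, DMSO, rt; then CuSO4·5H2O (30 mol%), MeOH, 0 °C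
Reagents that add atoms: nitrosobenzene, O=Nc1ccccc1
Why: Proline-catalysed α-aminoxylation, in which the more substituted (E)-enamine attacks the oxygen of acid-activated nitrosobenzene on one face so that L-proline should set the 3R centre, followed by copper-mediated N–O cleavage that leaves the stereocentre untouched.

Step 2
Reactants: 3 (3R)-3-hydroxy-6-methylhept-5-en-2-one
Product: 4 (3R)-3-{[tert-butyl(diphenyl)silyl]oxy}-6-methylhept-5-en-2-one
Conditions: TBDPSCl, imidazole, DMF, rt
Reagents that add atoms: tert-butyl(chloro)diphenylsilane, CC(C)(C)[Si](Cl)(c1ccccc1)c1ccccc1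
Why: Standard silylation of a secondary alcohol, chosen because the bulky, acid-stable silyl ether should survive the later enolisation, palladium and hot-acid steps.

Step 3
Reactants: 4 (3R)-3-{[tert-butyl(diphenyl)silyl]oxy}-6-methylhept-5-en-2-one
Product: 5 (3R)-3-{[tert-butyl(diphenyl)silyl]oxy}-6-methylhepta-1,5-dien-2-yl trifluoromethanesulfonate
Conditions: KN(SiMe3)2, THF, −78 °C; then PhNTf2, −78 to 0 °C; aq NH4Cl work-up
Reagents that add atoms: N-phenylbis(trifluoromethanesulfonimide), O=S(=O)(N(c1ccccc1)S(=O)(=O)C(F)(F)F)C(F)(F)F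
Why: Kinetic deprotonation by the hindered base should occur at the methyl group and not at the silyloxy-bearing methine, and O-triflation of the potassium enolate gives the 1,1-disubstituted enol triflate without touching the stereocentre.

Step 4
Reactants: 5 (3R)-3-{[tert-butyl(diphenyl)silyl]oxy}-6-methylhepta-1,5-dien-2-yl trifluoromethanesulfonate; 6 prop-2-enal (acrolein)
Product: 7 (2E,5R)-5-{[tert-butyl(diphenyl)silyl]oxy}-8-methyl-4-methylidenenona-2,7-dienal
Conditions: Pd(OAc)2 (5 mol%), Bu4NCl, NaHCO3, DMF, 40 °C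
Reagents that add atoms: none
Why: Heck reaction of an alkenyl triflate under ligand-free phase-transfer conditions, in which oxidative addition to zerovalent palladium, insertion of acrolein at its terminal carbon and syn β-hydride elimination should give the (E)-dienal.

Step 5
Reactants: 7 (2E,5R)-5-{[tert-butyl(diphenyl)silyl]oxy}-8-methyl-4-methylidenenona-2,7-dienal; 8 tert-butyl 3-oxopentanoate
Product: 11 (5R)-5-[(3R)-3-{[tert-butyl(diphenyl)silyl]oxy}-6-methylhepta-1,5-dien-2-yl]-2-methylcyclohex-2-en-1-one, via Michael adduct 9 (not isolated), via keto aldehyde 10 (not isolated)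
Conditions: (S)-2-{bis[3,5-bis(trifluoromethyl)phenyl][(trimethylsilyl)oxy]methyl}pyrrolidine (10 mol%), PhCO2H (10 mol%), toluene, rt; then TsOH·H2O (20 mol%), toluene, 80 °C (one pot)
Reagents that add atoms: none
Why: The amine condenses with 7 to an (E)-s-trans iminium ion, the enol of 8 adds to its β-carbon (ring bond C3–C4), and after hydrolysis the acid cleaves the tert-butyl ester, the β-keto acid loses CO2 and the ethyl ketone condenses with the aldehyde (ring bond C1–C6, then loss of water). The closest known reaction type is the amine-catalysed Michael addition of tert-butyl β-keto esters to enals followed by acid-induced decarboxylative aldol condensation to 5-substituted cyclohex-2-enones. The ring closes by a 6-(enolexo)-exo-trig aldol addition and dehydration to the conjugated trisubstituted enone, whereas closure through the other α-carbon would give a four-membered ring and should not compete. The one stereocentre that survives (C4 of the target ring, 5R in 11) is set by the catalyst, whose silyloxydiarylmethyl group covers one face of the iminium ion so that the nucleophile adds to the open face; the centre at the ester-bearing carbon is erased by decarboxylation. The step needs 1,4- rather than 1,6-addition to the conjugated 2,4-dienal, which should be secured by the larger LUMO coefficient at the β-carbon and by the branched silyloxyalkyl group twisting the 4-methylidene unit out of conjugation. It also needs catalyst control over the existing silyloxy stereocentre, which is expected because that centre sits beyond the 4-methylidene carbon and iminium shielding by this catalyst class usually overrides such remote substrate bias.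

Step 6
Reactants: 11 (5R)-5-[(3R)-3-{[tert-butyl(diphenyl)silyl]oxy}-6-methylhepta-1,5-dien-2-yl]-2-methylcyclohex-2-en-1-one
Product: 12 (5S,6S)-5-[(3R)-3-{[tert-butyl(diphenyl)silyl]oxy}-6-methylhepta-1,5-dien-2-yl]-6-hydroxy-2-methylcyclohex-2-en-1-one
Conditions: KN(SiMe3)2, THF, −78 °C; then 2-(phenylsulfonyl)-3-phenyloxaziridine, −78 °C; aq NH4Cl
Reagents that add atoms: 2-(phenylsulfonyl)-3-phenyloxaziridine, O=S(=O)(N1OC1c1ccccc1)c1ccccc1
Why: Kinetic α′-deprotonation gives the cross-conjugated potassium dienolate, which the N-sulfonyloxaziridine (Davis oxidation) should oxidise on the face anti to the adjacent side chain, as in the trans-selective trapping of 3-substituted cyclohexanone enolates, so that the new hydroxyl is trans to the side chain.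

Step 7
Reactants: 12 (5S,6S)-5-[(3R)-3-{[tert-butyl(diphenyl)silyl]oxy}-6-methylhepta-1,5-dien-2-yl]-6-hydroxy-2-methylcyclohex-2-en-1-one; 13 3-methylbut-2-enoyl chloride
Product: 14 (1S,6S)-6-[(3R)-3-{[tert-butyl(diphenyl)silyl]oxy}-6-methylhepta-1,5-dien-2-yl]-3-methyl-2-oxocyclohex-3-en-1-yl 3-methylbut-2-enoate
Conditions: 13 (1.5 equiv), pyridine, DMAP (cat.), CH2Cl2, 0 °C to rt
Reagents that add atoms: none
Why: DMAP-catalysed acylation of the secondary acyloin hydroxyl, done directly after the hydroxylation so that the base-sensitive α-hydroxy enone is capped before further handling, with pyridine instead of a trialkylamine to limit ketene formation and double-bond migration in the senecioyl group.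

Step 8
Reactants: 14 (1S,6S)-6-[(3R)-3-{[tert-butyl(diphenyl)silyl]oxy}-6-methylhepta-1,5-dien-2-yl]-3-methyl-2-oxocyclohex-3-en-1-yl 3-methylbut-2-enoate
Product: 15 (1S,6S)-6-[(3R)-3-hydroxy-6-methylhepta-1,5-dien-2-yl]-3-methyl-2-oxocyclohex-3-en-1-yl 3-methylbut-2-enoate
Conditions: HF·pyridine, pyridine, THF, 0 °C to rt
Reagents that add atoms: none
Why: Fluoride cleavage of the silyl ether under buffered, mildly acidic conditions, which should leave the ring ester and the enone untouched; acyl migration to the freed hydroxyl is not expected because the two oxygen-bearing carbons are 1,4-related.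

Step 9
Reactants: 15 (1S,6S)-6-[(3R)-3-hydroxy-6-methylhepta-1,5-dien-2-yl]-3-methyl-2-oxocyclohex-3-en-1-yl 3-methylbut-2-enoate; 13 3-methylbut-2-enoyl chloride
Product: 16 (1S,6S)-3-methyl-6-[(3R)-6-methyl-3-[(3-methylbut-2-enoyl)oxy]hepta-1,5-dien-2-yl]-2-oxocyclohex-3-en-1-yl 3-methylbut-2-enoate
Conditions: 13 (1.5 equiv), pyridine, DMAP (cat.), CH2Cl2, 0 °C to rt
Reagents that add atoms: none
Why: DMAP-catalysed acylation of the allylic secondary alcohol under the conditions of step 7, which installs the second senecioate without disturbing the α-acyloxy enone.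

Step 10
Reactants: 16 (1S,6S)-3-methyl-6-[(3R)-6-methyl-3-[(3-methylbut-2-enoyl)oxy]hepta-1,5-dien-2-yl]-2-oxocyclohex-3-en-1-yl 3-methylbut-2-enoate
Product: 17 (1S,2S,6S)-2-hydroxy-3-methyl-6-[(3R)-6-methyl-3-[(3-methylbut-2-enoyl)oxy]hepta-1,5-dien-2-yl]cyclohex-3-en-1-yl 3-methylbut-2-enoate
Conditions: NaBH4, CeCl3·7H2O, MeOH, −78 °C
Reagents that add atoms: none
Why: Luche reduction, in which axial 1,2-hydride delivery to the diequatorial half-chair should give the pseudo-equatorial alcohol, trans to the neighbouring ester and cis to the side chain, while the conjugated esters are not reduced.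

Step 11
Reactants: 17 (1S,2S,6S)-2-hydroxy-3-methyl-6-[(3R)-6-methyl-3-[(3-methylbut-2-enoyl)oxy]hepta-1,5-dien-2-yl]cyclohex-3-en-1-yl 3-methylbut-2-enoate
Product: 18 (1R,2R,3S,4S,6S)-2-hydroxy-1-methyl-4-[(3R)-6-methyl-3-[(3-methylbut-2-enoyl)oxy]hepta-1,5-dien-2-yl]-7-oxabicyclo[4.1.0]heptan-3-yl 3-methylbut-2-enoate
Conditions: VO(acac)2 (5 mol%), t-BuOOH (in decane), CH2Cl2, 0 °C to rt
Reagents that add atoms: tert-butyl hydroperoxide, CC(C)(C)OO
Why: Hydroxyl-directed epoxidation, in which the vanadium alkoxide of the allylic alcohol delivers oxygen to the ring double bond on the face of the hydroxyl group (cis to the side chain), while the side-chain alkenes lack a free allylic hydroxyl and the enoates are electron-poor.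

Step 12
Reactants: 18 (1R,2R,3S,4S,6S)-2-hydroxy-1-methyl-4-[(3R)-6-methyl-3-[(3-methylbut-2-enoyl)oxy]hepta-1,5-dien-2-yl]-7-oxabicyclo[4.1.0]heptan-3-yl 3-methylbut-2-enoate
Product: 19 (1S,3S,4S,6S)-1-methyl-4-[(3R)-6-methyl-3-[(3-methylbut-2-enoyl)oxy]hepta-1,5-dien-2-yl]-2-oxo-7-oxabicyclo[4.1.0]heptan-3-yl 3-methylbut-2-enoate
Conditions: Dess–Martin periodinane, CH2Cl2, rt
Reagents that add atoms: none
Why: Dess–Martin oxidation of the secondary epoxy alcohol to the α,β-epoxy ketone under near-neutral conditions that should neither epimerise the acyloxy-bearing carbon nor open the oxirane.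

**Compound list**

1 | 6-methylhept-5-en-2-one (sulcatone) | CC(=O)CCC=C(C)C | starting material
2 | (3R)-6-methyl-3-[(phenylamino)oxy]hept-5-en-2-one | CC(=O)[C@@H](CC=C(C)C)ONc1ccccc1 | intermediate
3 | (3R)-3-hydroxy-6-methylhept-5-en-2-one | CC(=O)[C@@H](CC=C(C)C)O | intermediate
4 | (3R)-3-{[tert-butyl(diphenyl)silyl]oxy}-6-methylhept-5-en-2-one | CC(=O)[C@@H](CC=C(C)C)O[Si](c1ccccc1)(c1ccccc1)C(C)(C)C | intermediate
5 | (3R)-3-{[tert-butyl(diphenyl)silyl]oxy}-6-methylhepta-1,5-dien-2-yl trifluoromethanesulfonate | C=C(OS(=O)(=O)C(F)(F)F)[C@@H](CC=C(C)C)O[Si](c1ccccc1)(c1ccccc1)C(C)(C)C | intermediate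
6 | prop-2-enal (acrolein) | C=CC=O | starting material
7 | (2E,5R)-5-{[tert-butyl(diphenyl)silyl]oxy}-8-methyl-4-methylidenenona-2,7-dienal | O=C/C=C/C(=C)[C@@H](CC=C(C)C)O[Si](c1ccccc1)(c1ccccc1)C(C)(C)C | intermediate
8 | tert-butyl 3-oxopentanoate | CCC(=O)CC(=O)OC(C)(C)C | starting material
9 | tert-butyl (3R)-3-[(3R)-3-{[tert-butyl(diphenyl)silyl]oxy}-6-methylhepta-1,5-dien-2-yl]-5-oxo-2-propanoylpentanoate (both C-2 epimers) | CCC(=O)C(C(=O)OC(C)(C)C)[C@@H](CC=O)C(=C)[C@@H](CC=C(C)C)O[Si](c1ccccc1)(c1ccccc1)C(C)(C)C | intermediate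
10 | (3R)-3-[(3R)-3-{[tert-butyl(diphenyl)silyl]oxy}-6-methylhepta-1,5-dien-2-yl]-5-oxoheptanal | CCC(=O)C[C@@H](CC=O)C(=C)[C@@H](CC=C(C)C)O[Si](c1ccccc1)(c1ccccc1)C(C)(C)C | intermediate
11 | (5R)-5-[(3R)-3-{[tert-butyl(diphenyl)silyl]oxy}-6-methylhepta-1,5-dien-2-yl]-2-methylcyclohex-2-en-1-one | C=C([C@@H](CC=C(C)C)O[Si](c1ccccc1)(c1ccccc1)C(C)(C)C)[C@@H]1CC=C(C)C(=O)C1 | intermediate
12 | (5S,6S)-5-[(3R)-3-{[tert-butyl(diphenyl)silyl]oxy}-6-methylhepta-1,5-dien-2-yl]-6-hydroxy-2-methylcyclohex-2-en-1-one (hydroxyl trans to side chain) | C=C([C@@H](CC=C(C)C)O[Si](c1ccccc1)(c1ccccc1)C(C)(C)C)[C@@H]1CC=C(C)C(=O)[C@H]1O | intermediate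
13 | 3-methylbut-2-enoyl chloride (senecioyl chloride) | CC(C)=CC(=O)Cl | starting material
14 | (1S,6S)-6-[(3R)-3-{[tert-butyl(diphenyl)silyl]oxy}-6-methylhepta-1,5-dien-2-yl]-3-methyl-2-oxocyclohex-3-en-1-yl 3-methylbut-2-enoate | C=C([C@@H](CC=C(C)C)O[Si](c1ccccc1)(c1ccccc1)C(C)(C)C)[C@@H]1CC=C(C)C(=O)[C@H]1OC(=O)C=C(C)C | intermediate
15 | (1S,6S)-6-[(3R)-3-hydroxy-6-methylhepta-1,5-dien-2-yl]-3-methyl-2-oxocyclohex-3-en-1-yl 3-methylbut-2-enoate | C=C([C@@H](CC=C(C)C)O)[C@@H]1CC=C(C)C(=O)[C@H]1OC(=O)C=C(C)C | intermediate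
16 | (1S,6S)-3-methyl-6-[(3R)-6-methyl-3-[(3-methylbut-2-enoyl)oxy]hepta-1,5-dien-2-yl]-2-oxocyclohex-3-en-1-yl 3-methylbut-2-enoate | C=C([C@@H](CC=C(C)C)OC(=O)C=C(C)C)[C@@H]1CC=C(C)C(=O)[C@H]1OC(=O)C=C(C)C | intermediate
17 | (1S,2S,6S)-2-hydroxy-3-methyl-6-[(3R)-6-methyl-3-[(3-methylbut-2-enoyl)oxy]hepta-1,5-dien-2-yl]cyclohex-3-en-1-yl 3-methylbut-2-enoate (hydroxyl cis to side chain, trans to ring ester) | C=C([C@@H](CC=C(C)C)OC(=O)C=C(C)C)[C@@H]1CC=C(C)[C@H](O)[C@H]1OC(=O)C=C(C)C | intermediate
18 | (1R,2R,3S,4S,6S)-2-hydroxy-1-methyl-4-[(3R)-6-methyl-3-[(3-methylbut-2-enoyl)oxy]hepta-1,5-dien-2-yl]-7-oxabicyclo[4.1.0]heptan-3-yl 3-methylbut-2-enoate (oxirane cis to hydroxyl and side chain) | C=C([C@@H](CC=C(C)C)OC(=O)C=C(C)C)[C@@H]1C[C@@H]2O[C@]2(C)[C@H](O)[C@H]1OC(=O)C=C(C)C | intermediate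
19 | (1S,3S,4S,6S)-1-methyl-4-[(3R)-6-methyl-3-[(3-methylbut-2-enoyl)oxy]hepta-1,5-dien-2-yl]-2-oxo-7-oxabicyclo[4.1.0]heptan-3-yl 3-methylbut-2-enoate (CNP0140369.1) | C=C([C@@H](CC=C(C)C)OC(=O)C=C(C)C)[C@@H]1C[C@@H]2O[C@]2(C)C(=O)[C@H]1OC(=O)C=C(C)C | target

**Step count**

Total steps: 12. Longest linear sequence: 12 steps (1 to 19); compounds 6, 8 and 13 are purchased.

**Steps most likely to fail**

Step 5. The hot-acid stage may cleave the allylic silyl ether or cyclise and isomerise the diene faster than the decarboxylative aldol condensation closes the ring; competing 1,6-addition at the unsubstituted methylidene terminus in the Michael stage would add to this. The fallback sets out from 7 and returns at 11, and removes the activating group without acid. Prop-2-en-1-yl 3-oxopentanoate F1, made from methyl 3-oxopentanoate and allyl alcohol (DMAP, toluene, reflux), would be added to 7 under the amine catalyst of step 5 to give the allyl ester Michael adduct F2. Pd(PPh3)4 and pyrrolidine in THF at rt should then transfer the allyl group from zerovalent palladium to the amine and release CO2, giving keto aldehyde 10. Pyrrolidine with acetic acid should finally close 10 to enone 11 by an amine-mediated aldol condensation.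

Step 4. Acrolein may polymerise and insert too slowly, so that the alkenylpalladium intermediate decomposes before coupling. The fallback sets out from 5 and returns at 7. Stille coupling of 5 with (E)-3-(tributylstannyl)prop-2-en-1-ol (Pd(PPh3)4, LiCl, THF, 60 °C) should give the dienol F3 with the E geometry fixed by the stannane, and MnO2 in CH2Cl2 should oxidise its allylic alcohol to dienal 7.

Step 10. Hydride may be delivered with poor facial control next to the acyloxy-bearing carbon (polar attack anti to the C–O bond competes with axial attack), and the new hydroxyl may then take over the neighbouring acyl group before or during the epoxidation. The fallback sets out from 11 and returns at 19, and moves the redox and epoxidation steps in front of the oxygenation of C3. Luche reduction of 11, controlled by the side chain alone as in the reduction of carvone, should give the cis-cyclohexenol F4. VO(acac)2 with t-BuOOH should give the syn epoxy alcohol F5, and Dess–Martin oxidation the epoxy ketone F6. Its only enolisable position would then be hydroxylated (KN(SiMe3)2, then 2-(phenylsulfonyl)-3-phenyloxaziridine) anti to both the side chain and the oxirane to give the hydroxy epoxy ketone F7. Acylation with 13 (pyridine, DMAP) should give the ring ester F8, HF·pyridine should free the side-chain alcohol F9, and a second acylation with 13 should give 19.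

Further compounds
F1 | step 5 | prop-2-en-1-yl 3-oxopentanoate | CCC(=O)CC(=O)OCC=C
F2 | step 5 | prop-2-en-1-yl (3R)-3-[(3R)-3-{[tert-butyl(diphenyl)silyl]oxy}-6-methylhepta-1,5-dien-2-yl]-5-oxo-2-propanoylpentanoate (both C-2 epimers) | CCC(=O)C(C(=O)OCC=C)[C@@H](CC=O)C(=C)[C@@H](CC=C(C)C)O[Si](c1ccccc1)(c1ccccc1)C(C)(C)C
F3 | step 4 | (2E,5R)-5-{[tert-butyl(diphenyl)silyl]oxy}-8-methyl-4-methylidenenona-2,7-dien-1-ol | OC/C=C/C(=C)[C@@H](CC=C(C)C)O[Si](c1ccccc1)(c1ccccc1)C(C)(C)C
F4 | step 10 | (1R,5R)-5-[(3R)-3-{[tert-butyl(diphenyl)silyl]oxy}-6-methylhepta-1,5-dien-2-yl]-2-methylcyclohex-2-en-1-ol | C=C([C@@H](CC=C(C)C)O[Si](c1ccccc1)(c1ccccc1)C(C)(C)C)[C@@H]1CC=C(C)[C@H](O)C1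
F5 | step 10 | (1R,2R,4S,6S)-4-[(3R)-3-{[tert-butyl(diphenyl)silyl]oxy}-6-methylhepta-1,5-dien-2-yl]-1-methyl-7-oxabicyclo[4.1.0]heptan-2-ol | C=C([C@@H](CC=C(C)C)O[Si](c1ccccc1)(c1ccccc1)C(C)(C)C)[C@@H]1C[C@@H]2O[C@]2(C)[C@H](O)C1
F6 | step 10 | (1S,4R,6S)-4-[(3R)-3-{[tert-butyl(diphenyl)silyl]oxy}-6-methylhepta-1,5-dien-2-yl]-1-methyl-7-oxabicyclo[4.1.0]heptan-2-one | C=C([C@@H](CC=C(C)C)O[Si](c1ccccc1)(c1ccccc1)C(C)(C)C)[C@@H]1C[C@@H]2O[C@]2(C)C(=O)C1
F7 | step 10 | (1S,3S,4S,6S)-4-[(3R)-3-{[tert-butyl(diphenyl)silyl]oxy}-6-methylhepta-1,5-dien-2-yl]-3-hydroxy-1-methyl-7-oxabicyclo[4.1.0]heptan-2-one | C=C([C@@H](CC=C(C)C)O[Si](c1ccccc1)(c1ccccc1)C(C)(C)C)[C@@H]1C[C@@H]2O[C@]2(C)C(=O)[C@H]1O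
F8 | step 10 | (1S,3S,4S,6S)-4-[(3R)-3-{[tert-butyl(diphenyl)silyl]oxy}-6-methylhepta-1,5-dien-2-yl]-1-methyl-2-oxo-7-oxabicyclo[4.1.0]heptan-3-yl 3-methylbut-2-enoate | C=C([C@@H](CC=C(C)C)O[Si](c1ccccc1)(c1ccccc1)C(C)(C)C)[C@@H]1C[C@@H]2O[C@]2(C)C(=O)[C@H]1OC(=O)C=C(C)C
F9 | step 10 | (1S,3S,4S,6S)-4-[(3R)-3-hydroxy-6-methylhepta-1,5-dien-2-yl]-1-methyl-2-oxo-7-oxabicyclo[4.1.0]heptan-3-yl 3-methylbut-2-enoate | C=C([C@@H](CC=C(C)C)O)[C@@H]1C[C@@H]2O[C@]2(C)C(=O)[C@H]1OC(=O)C=C(C)C
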